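**Assumption (one line).** The absolute sense of induction of the two chiral catalysts (steps 2 and 3) is assigned by the usual models; the catalyst enantiomer named is the one expected to give the stated configuration, and its antipode would be used unchanged otherwise.

Abbreviation: Bpin = 4,4,5,5-tetramethyl-1,3,2-dioxaborolan-2-yl. Ring positions of all carbocycles are quoted in the target numbering defined below; lactone positions use oxan-2-one numbering.

## Analysis of the target

The target is (1S,2S,4R,5S)-2-bromo-1-[(E)-2-bromoethenyl]-4,5-dichloro-1,5-dimethylcyclohexane. The ring is numbered C1 = C(CH3)(CH=CHBr), C2 = CHBr, C3 = CH2, C4 = CHCl, C5 = C(CH3)Cl, C6 = CH2. There are four stereocentres, two of them fully substituted (quaternary C1 and the tertiary chloride C5). The bromovinyl arm, the C2 bromine and both chlorines lie on one face and both methyl groups on the other. Hence Br is cis to the vinyl arm, the two chlorines are cis (a syn-dichloride) and C2–Br/C4–Cl are cis-1,3. In the better chair the C2 bromine and C4 chlorine are equatorial, the C5 chlorine and the bromovinyl group axial, and both methyls equatorial.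

The tertiary chloride ionises and eliminates easily, and the (E)-bromoalkene is sensitive to strong base and low-valent metals. The final compound has no protecting-group handle, so all four halogens must arrive late and under mild conditions.

Three things make the synthesis hard. The C2 bromide is neopentyl-like (next to quaternary C1), so ordinary SN2 entry is unattractive. A syn-dichloride that includes a tertiary carbon cannot come from normal anti addition of chlorine. The quaternary centre must be made as one enantiomer.

The strategy rests on the C1–C6 bond. It joins quaternary C1 to a CH2 that is allylic to a C4=C5 alkene carrying the C5 methyl, which is the π bond from which both C–Cl bonds can be made. In that form C1 (with its arm at the carboxyl level) is the α-carbon of a δ-lactone enolate and C4 is the lactone carbinol carbon bearing an isopropenyl group, so a [3,3] shift can forge C1–C6.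

## Retrosynthetic reasoning

**C4–Cl and C5–Cl (19 ⇐ 18 ⇐ 17 ⇐ 16).** Both C–Cl bonds are cut back to the C4=C5 alkene of 16, the only place where two adjacent halogenated carbons can derive from one π bond. Because the chlorines are cis, the forward sequence must be a net syn addition. A one-step selenium-catalysed syn-dichlorination is established for 1,2-disubstituted alkenes, but with a trisubstituted alkene the selenium(IV) adduct is expected to divert to allylic chloride, so it is not relied on. Instead the alkene is epoxidised on the face away from Br and the vinyl arm (17), chloride opens the tertiary carbon with inversion (18), and the remaining secondary alcohol is replaced by chloride with inversion (19). Two inversions on an epoxide amount to a syn-dichlorination on the face opposite the oxygen.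

**C2–Br (16 ⇐ 14).** The neopentyl C–Br bond is cut to a C–B bond of opposite configuration. A boronate complex can be brominated at carbon with inversion, which avoids nucleophilic substitution next to the quaternary centre. Boron must therefore be trans to the vinyl arm in 14.

**Bromovinyl arm (14 ⇐ 13 ⇐ 12 ⇐ 11 ⇐ 10).** The CH=CHBr double bond is cut to aldehyde 13 (one-carbon bromo-olefination, E-selective on a hindered aldehyde). The aldehyde is traced through alcohol 12 and ester 11 to acid 10. The olefination is placed before the bromodeboronation so that no hydroxyl protection is needed and the group beside the reacting carbon is a flat vinyl unit and not a silyloxymethyl group.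

**C1–C6 (10 ⇐ 7, the key disconnection).** Cutting C1–C6 and re-forming the C4–O bond leads to lactone 7. Its α-carbon is C1, its carbinol carbon is C4 and its isopropenyl group supplies C5, the C5 methyl and C6. The forward reaction is the Claisen rearrangement of the lactone silyl ketene acetal. It closes the ring, places the alkene at C4=C5 and transfers the configuration of the carbinol carbon to quaternary C1. A substituent cis to the isopropenyl group in the lactone ends trans to the carboxyl group, so the 4,6-cis boronate gives the relation required above.

**Lactone C–O and C–B (7 ⇐ 6 ⇐ 4 + 5).** Opening the lactone gives δ-hydroxy ester 6. Its C–B bond is cut to the enoate 4 and diboron 5 (ligand-controlled copper-catalysed conjugate borylation). The α-centre is left uncontrolled because it is erased on enolisation.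

**Carbinol centre (4 ⇐ 2 + 3 ⇐ 1).** The C–C bond between the carbinol carbon and the γ-carbon of the enoate is cut to methacrolein 3 and silyl dienolate 2 from ethyl tiglate 1 (catalytic asymmetric vinylogous aldol). This single catalytic step sets the centre from which C1 is later derived.

## Alternatives that were turned down

**Alternative 1:** Disconnection of C1–C6, C2–Br and a temporary C5–O bond in one step. The acyclic chlorodienol A2, (2Z,5R)-5-chloro-2,6-dimethylhepta-2,6-dien-1-ol, would be treated with an electrophilic bromine donor. The Z-trisubstituted alkene is brominated, the 1,1-disubstituted alkene adds anti to the new C–Br bond, and the primary hydroxyl captures the C5 cation to give the bridged ether A1, (1S,2S,4R,5S)-2-bromo-4-chloro-1,5-dimethyl-6-oxabicyclo[3.2.1]octane.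
- For: it makes the ring, the quaternary centre and the neopentyl C2–Br bond together, and the anti addition gives the cis Br/arm relation directly. On the C–Br bond it is stronger than the chosen route, which needs a boron detour.
- Against: C5 ends as a tertiary ether that must be exchanged for chloride with retention, an SN1 process with no reliable facial control and easy elimination. The secondary allylic chloride in A2 is labile, deactivates the alkene that must act as nucleophile, and is the only source of absolute configuration.
- Comparison: the chosen route is longer but sets each centre by a separate, understood event, and it makes the tertiary chloride by a stereospecific epoxide opening.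

**Alternative 2:** Disconnection of C1–C2 and C5–C6 by a [4+2] cycloaddition of methacrolein 3 with the aminosiloxydiene A4, (E)-3-[(tert-butyldimethylsilyl)oxy]-N,N-dimethylbuta-1,3-dien-1-amine. A chiral hydrogen-bond donor or a chromium(III)–salen Lewis acid would catalyse it, and acidic work-up would release A3, (1R)-1-methyl-4-oxocyclohex-2-ene-1-carbaldehyde.
- For: this is the best-precedented and shortest way to the quaternary centre (one catalytic step from commercial materials). The arm is already an aldehyde and the enone offers C2 for conjugate borylation. On speed and certainty of the quaternary centre it is stronger than the chosen route.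
- Against: A3 lacks the C5 methyl and carries oxygen at C4. The methyl and the tertiary chlorine would have to be introduced by two enolate functionalisations, the ketone turned into the secondary chloride beside a fully substituted carbon, and two carbonyl groups kept apart. All three remaining centres would depend on substrate control from a quaternary carbon whose two substituents differ little in size.
- Comparison: the chosen key step delivers a ring that already holds the C5 methyl, the C4=C5 alkene and a configured C2–B bond.

**Alternative 3:** Disconnection of C1–C2 by a ring-closing palladium allylic alkylation. In the acyclic precursor A6, methyl (2E,5Z)-1-[dimethyl(phenyl)silyl]-3,5-dimethyl-8,8-bis(Bpin)octa-2,5-dien-1-yl carbonate, alkoxide activation of the geminal bis(boronate) would give an α-boryl carbanion. This attacks the trisubstituted terminus of the silyl-substituted π-allyl complex (6-exo) to give A5, 2-{(1R,6R)-6-[(E)-2-(dimethylphenylsilyl)ethenyl]-4,6-dimethylcyclohex-3-en-1-yl}-4,4,5,5-tetramethyl-1,3,2-dioxaborolane.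
- For: ring, quaternary centre and C–B centre arise in one step, and the arm arrives as a vinylsilane convertible to the bromoalkene without redox steps. After ring closure it is shorter than the chosen route (A5 corresponds to 14).
- Against: one catalyst would have to control two new centres at once (the π-allyl face and which boryl group is lost). Attack of a hindered secondary nucleophile at a fully substituted allyl terminus is demanding, and A6 with its Z-trisubstituted alkene is itself a multistep target.
- Comparison: the chosen route sets the C–B centre by ligand-controlled borylation and the quaternary centre by suprafacial transfer, in separate steps, and pays for this with more steps after ring closure.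

Key step: step 5

## Route

**Step 1**
Reactants: 1 ethyl (E)-2-methylbut-2-enoate
Product: 2 tert-butyl[(1-ethoxy-2-methylbuta-1,3-dien-1-yl)oxy]dimethylsilane
Conditions: LDA, THF, −78 °C; TBSCl, DMPU, −78 °C → rt
Reagents that add atoms: tert-butyldimethylsilyl chloride, CC(C)(C)[Si](C)(C)Cl
Why: γ-Deprotonation of the tiglate gives the extended dienolate, which is O-silylated (silyl dienolate formation); the polar cosolvent suppresses amide conjugate addition and favours O-silylation. No stereocentre is formed and the ketene acetal geometry is irrelevant.

**Step 2**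
Reactants: 2 tert-butyl[(1-ethoxy-2-methylbuta-1,3-dien-1-yl)oxy]dimethylsilane; 3 methacrolein
Product: 4 ethyl (2E,5R)-5-hydroxy-2,6-dimethylhepta-2,6-dienoate
Conditions: SiCl4, (R,R)-binaphthyldiamine bisphosphoramide (5 mol%), i-Pr2NEt (cat.), CH2Cl2, −78 °C; aq. NaHCO3
Reagents that add atoms: none
Why: Catalytic asymmetric vinylogous Mukaiyama aldol addition under Lewis-base-activated SiCl4; reaction through the γ-carbon gives the E-enoate. The chiral silicon cation directs the dienolate to the Re face of the enal, which sets the 5R carbinol centre.

**Step 3**
Reactants: 4 ethyl (2E,5R)-5-hydroxy-2,6-dimethylhepta-2,6-dienoate; 5 bis(pinacolato)diboron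
Product: 6 ethyl (3R,5R)-5-hydroxy-2,6-dimethyl-3-(Bpin)hept-6-enoate (mixture at C2)
Conditions: CuCl (5 mol%), NaOt-Bu (10 mol%), (R,S)-Josiphos (5 mol%), MeOH (2 equiv), THF, rt
Reagents that add atoms: none
Why: Copper(I)–boryl conjugate addition to the enoate (catalytic asymmetric β-borylation), with methanol turning over the copper enolate; the ligand fixes the face of boron delivery and gives 3R, since the remote carbinol exerts little bias. The protonated α-centre is uncontrolled and is erased in step 5; the isolated 1,1-disubstituted alkene does not react.

**Step 4**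
Reactants: 6 ethyl (3R,5R)-5-hydroxy-2,6-dimethyl-3-(Bpin)hept-6-enoate
Product: 7 (4R,6R)-3-methyl-6-(prop-1-en-2-yl)-4-(Bpin)oxan-2-one (4,6-cis; mixture at C3)
Conditions: PPTS (10 mol%), toluene, 80 °C
Reagents that add atoms: none
Why: Acid-catalysed lactonisation of a δ-hydroxy ester; no stereocentre is touched. Any 4,6-trans lactone from imperfect selectivity in steps 2 and 3 is a diastereomer and should be removable here by chromatography, which also raises enantiomeric purity.

**Step 5 (key step)**
Reactants: 7 (4R,6R)-3-methyl-6-(prop-1-en-2-yl)-4-(Bpin)oxan-2-one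
Product: 10 (1R,6R)-1,3-dimethyl-6-(Bpin)cyclohex-3-ene-1-carboxylic acid, via silyl ketene acetal 8 (not isolated), via silyl ester 9 (not isolated)
Conditions: LDA, THF, −78 °C; TBSCl, DMPU, −78 °C → rt; toluene, 105 °C; AcOH–THF–H2O, rt
Reagents that add atoms: tert-butyldimethylsilyl chloride, CC(C)(C)[Si](C)(C)Cl (its silyl group is carried only by 8 and 9 and is lost on hydrolysis to 10)
Why: Deprotonation at C3 of 7 and O-silylation give ketene acetal 8, whose C3=C2(OSi)–O1–C6–C(CH3)=CH2 array undergoes a concerted suprafacial [3,3] shift on heating, forming the C3–CH2 bond (target C1–C6) as the allylic C6–O1 bond breaks. The closest known reaction type is the Ireland–Claisen rearrangement of lactone silyl ketene acetals, which converts ω-alkenyl lactones into cycloalkenecarboxylic acids. The two-carbon tether C4–C5 forces a boat-like, bicyclo[2.2.2]-shaped transition state, and the six-membered carbocycle closes in a formally 6-(enolexo)-endo-trig mode that is allowed because it is pericyclic; the new alkene is necessarily cis within the ring at target C4=C5. The only new stereocentre, quaternary C1, is controlled by the C6 carbinol centre: the allyl unit can reach only the face of the ketene acetal to which it is attached, so 6R gives the 1R acid. The boron-bearing carbon is not touched, and because it is cis to the isopropenyl group in 7 it ends trans to the carboxyl group. The step needs O- over C-silylation (secured by the fully substituted enolate carbon and TBSCl/DMPU) and rearrangement faster than decomposition of the β-boryl ketene acetal (pinacol boronates tolerate amide enolisation at −78 °C, and the flat Bpin group has a small steric demand in the crowded boat). The C3 epimer mixture of 7 converges because C3 is sp2 in 8; mild aqueous acid then cleaves silyl ester 9 to acid 10.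

**Step 6**
Reactants: 10 (1R,6R)-1,3-dimethyl-6-(Bpin)cyclohex-3-ene-1-carboxylic acid
Product: 11 methyl (1R,6R)-1,3-dimethyl-6-(Bpin)cyclohex-3-ene-1-carboxylate
Conditions: MeI, K2CO3, DMF, rt
Reagents that add atoms: iodomethane, CI
Why: O-Alkylation of the carboxylate (SN2 at methyl) is insensitive to the hindered α-quaternary carbon, unlike acid-catalysed esterification; boronate and alkene are inert.

**Step 7**
Reactants: 11 methyl (1R,6R)-1,3-dimethyl-6-(Bpin)cyclohex-3-ene-1-carboxylate
Product: 12 [(1R,6R)-1,3-dimethyl-6-(Bpin)cyclohex-3-en-1-yl]methanol
Conditions: DIBAL-H (2.5 equiv), CH2Cl2, −78 → 0 °C; Rochelle salt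
Reagents that add atoms: none
Why: Hydride reduction of the ester to the primary alcohol; DIBAL-H is chosen because it leaves the pinacol boronate intact, whereas LiAlH4 would attack the B–O bonds, and borane would hydroborate the ring alkene.

**Step 8**
Reactants: 12 [(1R,6R)-1,3-dimethyl-6-(Bpin)cyclohex-3-en-1-yl]methanol
Product: 13 (1R,6R)-1,3-dimethyl-6-(Bpin)cyclohex-3-ene-1-carbaldehyde
Conditions: Dess–Martin periodinane, CH2Cl2, rt
Reagents that add atoms: none
Why: Dess–Martin oxidation of a neopentyl primary alcohol; the aldehyde has no α-hydrogen and cannot epimerise, and the C–B bond is not oxidised by the iodinane.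

**Step 9**
Reactants: 13 (1R,6R)-1,3-dimethyl-6-(Bpin)cyclohex-3-ene-1-carbaldehyde
Product: 14 2-{(1R,6R)-6-[(E)-2-bromoethenyl]-4,6-dimethylcyclohex-3-en-1-yl}-4,4,5,5-tetramethyl-1,3,2-dioxaborolane
Conditions: CrBr2, CHBr3, THF, 50 °C
Reagents that add atoms: bromoform, BrC(Br)Br
Why: Takai olefination: the geminal dichromium species from bromoform adds to the aldehyde and anti elimination gives the (E)-bromoalkene, with E-selectivity highest for hindered aldehydes. The bromide salt avoids chloride/bromide scrambling, and chromium(II) leaves the boronate and ring alkene alone.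

**Step 10**
Reactants: 14 2-{(1R,6R)-6-[(E)-2-bromoethenyl]-4,6-dimethylcyclohex-3-en-1-yl}-4,4,5,5-tetramethyl-1,3,2-dioxaborolane
Product: 16 (4S,5S)-4-bromo-5-[(E)-2-bromoethenyl]-1,5-dimethylcyclohex-1-ene, via lithium boronate complex 15 (not isolated)
Conditions: 3,5-(CF3)2C6H3Li (from ArBr, n-BuLi), THF, −78 °C; NBS, −78 °C → rt
Reagents that add atoms: N-bromosuccinimide, O=C1CCC(=O)N1Br; 3,5-bis(trifluoromethyl)phenyllithium, [Li]c1cc(cc(c1)C(F)(F)F)C(F)(F)F (its aryl group is carried only by 15)
Why: The aryllithium adds to boron to give boronate complex 15, which is brominated at carbon on the side opposite boron (SE2 with inversion, the stereospecific bromodeboronation of secondary boronic esters); this turns the trans B/vinyl relation into the required cis Br/vinyl relation at C2. The electron-poor aryl group disfavours single-electron oxidation and is not itself brominated, and at −78 °C the boronate complex should outcompete the ring alkene for NBS.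

**Step 11**
Reactants: 16 (4S,5S)-4-bromo-5-[(E)-2-bromoethenyl]-1,5-dimethylcyclohex-1-ene
Product: 17 (1R,3S,4S,6S)-4-bromo-3-[(E)-2-bromoethenyl]-1,3-dimethyl-7-oxabicyclo[4.1.0]heptane
Conditions: mCPBA, NaHCO3, CH2Cl2, 0 °C
Reagents that add atoms: 3-chloroperoxybenzoic acid, OOC(=O)c1cccc(Cl)c1
Why: Prilezhaev epoxidation; the peracid selects the electron-rich trisubstituted ring alkene over the bromoalkene. It should approach the face away from the C2 bromine and the bromovinyl group, where only the C1 methyl is found, placing oxygen trans to both.

**Step 12**
Reactants: 17 (1R,3S,4S,6S)-4-bromo-3-[(E)-2-bromoethenyl]-1,3-dimethyl-7-oxabicyclo[4.1.0]heptane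
Product: 18 (1S,2S,4S,5S)-5-bromo-4-[(E)-2-bromoethenyl]-2-chloro-2,4-dimethylcyclohexan-1-ol
Conditions: HCl (anhydrous, Et2O), CH2Cl2, −40 → 0 °C
Reagents that add atoms: hydrogen chloride, Cl
Why: Acid-mediated epoxide opening at the tertiary carbon with inversion (Markovnikov, trans-diaxial) puts the C5 chlorine on the face of Br and the vinyl arm and leaves the C4 hydroxyl on the other face. Tertiary cation character and the trans-diaxial chair with both methyls equatorial favour the same regiochemistry.

**Step 13**
Reactants: 18 (1S,2S,4S,5S)-5-bromo-4-[(E)-2-bromoethenyl]-2-chloro-2,4-dimethylcyclohexan-1-ol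
Product: 19 (1S,2S,4R,5S)-2-bromo-1-[(E)-2-bromoethenyl]-4,5-dichloro-1,5-dimethylcyclohexane
Conditions: PPh3, CCl4, 70 °C
Reagents that add atoms: tetrachloromethane, ClC(Cl)(Cl)Cl
Why: Appel reaction: the axial alkoxyphosphonium is displaced by chloride with inversion (SN2), which places the C4 chlorine cis to the C5 chlorine and completes the net syn-dichlorination. The non-polar medium keeps ionisation, chlorine participation and E1 loss of the tertiary chloride low.

## Compound list

1 | ethyl (E)-2-methylbut-2-enoate | C/C=C(\C)C(=O)OCC | starting material
2 | tert-butyl[(1-ethoxy-2-methylbuta-1,3-dien-1-yl)oxy]dimethylsilane | C=CC(C)=C(OCC)O[Si](C)(C)C(C)(C)C | intermediate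
3 | methacrolein | C=C(C)C=O | starting material
4 | ethyl (2E,5R)-5-hydroxy-2,6-dimethylhepta-2,6-dienoate | C=C(C)[C@H](O)C/C=C(\C)C(=O)OCC | intermediate
5 | bis(pinacolato)diboron | CC1(C)OB(B2OC(C)(C)C(C)(C)O2)OC1(C)C | starting material
6 | ethyl (3R,5R)-5-hydroxy-2,6-dimethyl-3-(Bpin)hept-6-enoate | C=C(C)[C@H](O)C[C@@H](B1OC(C)(C)C(C)(C)O1)C(C)C(=O)OCC | intermediate
7 | (4R,6R)-3-methyl-6-(prop-1-en-2-yl)-4-(Bpin)oxan-2-one | CC(=C)[C@H]1C[C@@H](B2OC(C)(C)C(C)(C)O2)C(C)C(=O)O1 | intermediate
8 | tert-butyl(dimethyl){[(2R,4R)-5-methyl-2-(prop-1-en-2-yl)-4-(Bpin)-3,4-dihydro-2H-pyran-6-yl]oxy}silane | CC(=C)[C@H]1C[C@@H](B2OC(C)(C)C(C)(C)O2)C(C)=C(O[Si](C)(C)C(C)(C)C)O1 | intermediate (not isolated)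
9 | tert-butyldimethylsilyl (1R,6R)-1,3-dimethyl-6-(Bpin)cyclohex-3-ene-1-carboxylate | CC1=CC[C@@H](B2OC(C)(C)C(C)(C)O2)[C@](C)(C(=O)O[Si](C)(C)C(C)(C)C)C1 | intermediate (not isolated)
10 | (1R,6R)-1,3-dimethyl-6-(Bpin)cyclohex-3-ene-1-carboxylic acid | CC1=CC[C@@H](B2OC(C)(C)C(C)(C)O2)[C@](C)(C(=O)O)C1 | intermediate
11 | methyl (1R,6R)-1,3-dimethyl-6-(Bpin)cyclohex-3-ene-1-carboxylate | CC1=CC[C@@H](B2OC(C)(C)C(C)(C)O2)[C@](C)(C(=O)OC)C1 | intermediate
12 | [(1R,6R)-1,3-dimethyl-6-(Bpin)cyclohex-3-en-1-yl]methanol | CC1=CC[C@@H](B2OC(C)(C)C(C)(C)O2)[C@](C)(CO)C1 | intermediate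
13 | (1R,6R)-1,3-dimethyl-6-(Bpin)cyclohex-3-ene-1-carbaldehyde | CC1=CC[C@@H](B2OC(C)(C)C(C)(C)O2)[C@](C)(C=O)C1 | intermediate
14 | 2-{(1R,6R)-6-[(E)-2-bromoethenyl]-4,6-dimethylcyclohex-3-en-1-yl}-4,4,5,5-tetramethyl-1,3,2-dioxaborolane | CC1=CC[C@@H](B2OC(C)(C)C(C)(C)O2)[C@](C)(/C=C/Br)C1 | intermediate
15 | lithium [3,5-bis(trifluoromethyl)phenyl]{(1R,6R)-6-[(E)-2-bromoethenyl]-4,6-dimethylcyclohex-3-en-1-yl}(pinacolato)borate | [Li+].CC1=CC[C@@H]([B-]2(OC(C)(C)C(C)(C)O2)c2cc(cc(c2)C(F)(F)F)C(F)(F)F)[C@](C)(/C=C/Br)C1 | intermediate (not isolated)
16 | (4S,5S)-4-bromo-5-[(E)-2-bromoethenyl]-1,5-dimethylcyclohex-1-ene | CC1=CC[C@H](Br)[C@](C)(/C=C/Br)C1 | intermediate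
17 | (1R,3S,4S,6S)-4-bromo-3-[(E)-2-bromoethenyl]-1,3-dimethyl-7-oxabicyclo[4.1.0]heptane | C[C@@]12C[C@@](C)(/C=C/Br)[C@@H](Br)C[C@@H]1O2 | intermediate
18 | (1S,2S,4S,5S)-5-bromo-4-[(E)-2-bromoethenyl]-2-chloro-2,4-dimethylcyclohexan-1-ol | C[C@]1(Cl)C[C@@](C)(/C=C/Br)[C@@H](Br)C[C@@H]1O | intermediate
19 | (1S,2S,4R,5S)-2-bromo-1-[(E)-2-bromoethenyl]-4,5-dichloro-1,5-dimethylcyclohexane | C[C@]1(Cl)C[C@@](C)(/C=C/Br)[C@@H](Br)C[C@H]1Cl | target

## Step count and least certain steps

Total: 13 steps. Longest linear sequence: 13 steps (from 1; compounds 3 and 5 enter as reagents).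

**Step 5 (key step).** The fully substituted ketene acetal must pass through a boat in which the Bpin group sits beside the forming bond. The rearrangement may therefore be slow, and at the temperature needed silyl migration to carbon, hydrolysis or boron-assisted decomposition of the ketene acetal may compete. The lithium amide may also engage the boronate and prevent clean enolisation. The fallback changes the reactive intermediate and how it is made: soft enolisation of 7 with dicyclohexylboron triflate and triethylamine (CH2Cl2, −78 °C) would give the dicyclohexylboron ketene acetal F1. This uses no lithium amide and no chlorosilane, and boron ketene acetals of allylic esters rearrange at or below room temperature. F1 would rearrange to the acyloxyborane F2, and non-oxidative aqueous work-up would return the route at acid 10.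

**Step 10.** Attack of the bromine electrophile at the back of a carbon flanked by the quaternary centre is hindered. Single-electron oxidation of the boronate complex may take over and erode the stereospecificity, and the ring alkene may compete for NBS. The fallback sets out from 14: oxidation of the C–B bond with retention (NaBO3·4H2O, THF–H2O) would give (1R,6S)-6-[(E)-2-bromoethenyl]-4,6-dimethylcyclohex-3-en-1-ol F3. An Appel bromination (PPh3, CBr4) with inversion would then rejoin the route at 16. This substitution is itself hindered and prone to elimination, which is why it is the reserve and not the plan.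

**Step 13.** Displacement at C4 must pass beside the axial C5 chlorine. Participation of that chlorine (bridged chloronium, giving retention) or elimination toward C3 may outrun the SN2 reaction. The fallback sets out from 16 and uses a selenium nucleofuge in place of the oxyphosphonium. Benzeneselenenyl chloride would add anti to the ring alkene to give the Markovnikov adduct [(1S,2S,4S,5S)-5-bromo-4-[(E)-2-bromoethenyl]-2-chloro-2,4-dimethylcyclohexyl](phenyl)selane F4. Sulfuryl chloride would oxidise it to the selenium(IV) dichloride F5, and chloride (Bu4NCl) would displace selenium with inversion at low temperature, rejoining the route at 19.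

**Step 11.** Facial selectivity in the epoxidation rests on a modest steric and dipolar bias (Br and vinyl on one face, methyl on the other) and may be poor. The fallback replaces substrate control by reagent control: a fructose-derived chiral ketone/Oxone epoxidation (Shi epoxidation), with the ketone enantiomer matched to the required face, would convert 16 to 17. Material epoxidised on the wrong face is a separable diastereomer.

## Further compounds

F1 | step 5 | dicyclohexyl{[(2R,4R)-5-methyl-2-(prop-1-en-2-yl)-4-(Bpin)-3,4-dihydro-2H-pyran-6-yl]oxy}borane | CC(=C)[C@H]1C[C@@H](B2OC(C)(C)C(C)(C)O2)C(C)=C(OB(C2CCCCC2)C2CCCCC2)O1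
F2 | step 5 | dicyclohexylboryl (1R,6R)-1,3-dimethyl-6-(Bpin)cyclohex-3-ene-1-carboxylate | CC1=CC[C@@H](B2OC(C)(C)C(C)(C)O2)[C@](C)(C(=O)OB(C2CCCCC2)C2CCCCC2)C1
F3 | step 10 | (1R,6S)-6-[(E)-2-bromoethenyl]-4,6-dimethylcyclohex-3-en-1-ol | CC1=CC[C@@H](O)[C@](C)(/C=C/Br)C1
F4 | step 13 | [(1S,2S,4S,5S)-5-bromo-4-[(E)-2-bromoethenyl]-2-chloro-2,4-dimethylcyclohexyl](phenyl)selane | C[C@]1(Cl)C[C@@](C)(/C=C/Br)[C@@H](Br)C[C@@H]1[Se]c1ccccc1
F5 | step 13 | [(1S,2S,4S,5S)-5-bromo-4-[(E)-2-bromoethenyl]-2-chloro-2,4-dimethylcyclohexyl]dichloro(phenyl)-λ4-selane | C[C@]1(Cl)C[C@@](C)(/C=C/Br)[C@@H](Br)C[C@@H]1[Se](Cl)(Cl)c1ccccc1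
F0 | step 11 | none | none
A1 | alternative 1 | (1S,2S,4R,5S)-2-bromo-4-chloro-1,5-dimethyl-6-oxabicyclo[3.2.1]octane | C[C@]1(O2)C[C@@](C)(C2)[C@@H](Br)C[C@H]1Cl
A2 | alternative 1 | (2Z,5R)-5-chloro-2,6-dimethylhepta-2,6-dien-1-ol | OC/C(C)=C\C[C@@H](Cl)C(C)=C
A3 | alternative 2 | (1R)-1-methyl-4-oxocyclohex-2-ene-1-carbaldehyde | O=C1C=C[C@](C)(C=O)CC1
A4 | alternative 2 | (E)-3-[(tert-butyldimethylsilyl)oxy]-N,N-dimethylbuta-1,3-dien-1-amine | CN(C)/C=C/C(=C)O[Si](C)(C)C(C)(C)C
A5 | alternative 3 | 2-{(1R,6R)-6-[(E)-2-(dimethylphenylsilyl)ethenyl]-4,6-dimethylcyclohex-3-en-1-yl}-4,4,5,5-tetramethyl-1,3,2-dioxaborolane | CC1=CC[C@@H](B2OC(C)(C)C(C)(C)O2)[C@](C)(/C=C/[Si](C)(C)c2ccccc2)C1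
A6 | alternative 3 | methyl (2E,5Z)-1-[dimethyl(phenyl)silyl]-3,5-dimethyl-8,8-bis(4,4,5,5-tetramethyl-1,3,2-dioxaborolan-2-yl)octa-2,5-dien-1-yl carbonate | COC(=O)OC(/C=C(\C)C/C(C)=C\CC(B1OC(C)(C)C(C)(C)O1)B1OC(C)(C)C(C)(C)O1)[Si](C)(C)c1ccccc1
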